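**Retrosynthetic overview**

1. Atom labels: ring A = C1–C2–C3–C4–C5–C10, ring B = C5–C6–C7–C8–C9–C10, C11 = carbinol carbon on C7, C1' = benzylic carbon. Late stage: the three ArOH come from ArOMe, the two CHO from ArBr (Br/Li exchange, DMF), and the C4 carbinol from MeLi on a C4 ketone.
2. Key disconnection: ring B is opened at C6–C7 to a ring A α-methylene ketone (O=C4–C5=C6H2) whose quaternary C10 carries a homoprenyl chain. An acid-promoted enone–olefin cyclization closes ring B and places the oxygen on C11.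
3. Enabling feature: C4=O lies on ring A next to the ring-fusion carbon C5, which carries C6, and C7 (1,3 to C5 in ring B) bears the oxygenated C(CH3)2 carbon C11. This is the pattern left when a C7=C11 prenyl-type alkene attacks the C6 terminus of the enone O=C4–C5=C6 through C7 and the C11 cation is trapped by an oxygen nucleophile.
4. The precursor comes from copper-catalysed conjugate addition of a homoprenyl Grignard reagent to C10 of a 4-substituted 3-methylcyclohexenone (C9–C10 bond, anti to the C1 side chain), then α-methylenation at C5. The C1–C1' bond is made earlier by γ-(vinylogous) Mukaiyama–Michael addition of the silyl dienol ether of 3-methylcyclohex-2-enone to an o-quinone methide.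
5. Ring order: aromatic ring (purchased) → ring A (purchased as 3-methylcyclohex-2-enone) → ring B, closed last in step 7.

Key step: step 7

Remark: the sense of induction of the chiral phosphoric acid in step 3 is to be established on the first run.

**Step 1**
Reactants: 1 3-methylcyclohex-2-en-1-one
Product: 2 tert-butyl(dimethyl)[(3-methylcyclohexa-1,3-dien-1-yl)oxy]silane
Conditions: MeMgBr (1.1 equiv), FeCl3 (5 mol %), Et2O, −20 °C; then TBSCl, Et3N, HMPA, −20 °C → rt
Reagents that add atoms: tert-butyldimethylsilyl chloride, CC(C)(C)[Si](C)(C)Cl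
Why: Iron-catalysed γ-deprotonation by MeMgBr gives the thermodynamic, linearly conjugated dienolate, and O-silylation traps it as the 1-silyloxy-1,3-diene whose ring γ-carbon (later C1) is the nucleophilic terminus (thermodynamic silyl dienol ether formation).

**Step 2**
Reactants: 3 2-hydroxy-4,6-dimethoxybenzaldehyde
Product: 4 2-(1-hydroxy-3-methylbutyl)-3,5-dimethoxyphenol (racemic)
Conditions: i-BuMgBr (2.5 equiv), THF, 0 °C → rt; H2O (pH 7) quench; used crude
Reagents that add atoms: isobutylmagnesium bromide, CC(C)C[Mg]Br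
Why: Grignard 1,2-addition to the aldehyde after the first equivalent has deprotonated the phenol; the carbinol stereocentre is of no consequence because it becomes trigonal in step 3.

**Step 3**
Reactants: 2 tert-butyl(dimethyl)[(3-methylcyclohexa-1,3-dien-1-yl)oxy]silane; 4 2-(1-hydroxy-3-methylbutyl)-3,5-dimethoxyphenol
Product: 6 (4R)-4-[(1R)-1-(2-hydroxy-4,6-dimethoxyphenyl)-3-methylbutyl]-3-methylcyclohex-2-en-1-one, via o-quinone methide 5 (not isolated)
Conditions: 3,3'-bis(2,4,6-triisopropylphenyl)-1,1'-binaphthyl-2,2'-diyl hydrogen phosphate (10 mol %, enantiomer chosen for the configuration of 6), toluene, 0 °C → rt; then 1 M HCl, THF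
Reagents that add atoms: none
Why: Proposed new method: the chiral phosphoric acid dehydrates 4 to the hydrogen-bonded o-quinone methide 5 (isobutyl syn to the carbonyl, away from the ortho methoxy group), and the dienol ether adds through its γ-carbon in an endo, [4+2]-like transition state with ring A under the quinone methide, which sets C1' and C1 together, while the released water takes up the silyl group and regenerates the enone; the absolute configuration is dictated by the catalyst pocket; the closest known reaction types are chiral phosphoric acid-catalysed conjugate additions and [4+2] reactions of enol-type nucleophiles with in situ o-quinone methides, and the acid-mediated vinylogous Mukaiyama–Michael (γ-) coupling of silyl dienol ethers with benzylic cation equivalents.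

**Step 4**
Reactants: 6 (4R)-4-[(1R)-1-(2-hydroxy-4,6-dimethoxyphenyl)-3-methylbutyl]-3-methylcyclohex-2-en-1-one
Product: 7 (4R)-3-methyl-4-[(1R)-3-methyl-1-(2,4,6-trimethoxyphenyl)butyl]cyclohex-2-en-1-one
Conditions: MeI, K2CO3, acetone, 50 °C
Reagents that add atoms: iodomethane, CI
Why: Williamson O-methylation of the only phenol (K2CO3 is too weak to epimerise the γ-stereocentre) removes the acidic proton and the possibility of oxa-Michael closure onto C10 before the organometallic steps.

**Step 5**
Reactants: 7 (4R)-3-methyl-4-[(1R)-3-methyl-1-(2,4,6-trimethoxyphenyl)butyl]cyclohex-2-en-1-one; 8 5-bromo-2-methylpent-2-ene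
Product: 10 trimethyl({(3R,4R)-3-methyl-3-(4-methylpent-3-en-1-yl)-4-[(1R)-3-methyl-1-(2,4,6-trimethoxyphenyl)butyl]cyclohex-1-en-1-yl}oxy)silane, via Grignard reagent 9 (not isolated)
Conditions: 8, Mg, THF; then 7, CuBr·SMe2 (20 mol %), TMSCl, HMPA, THF, −78 → −30 °C; Et3N, aq. NaHCO3; used crude
Reagents that add atoms: chlorotrimethylsilane, C[Si](C)(C)Cl
Why: TMSCl-accelerated copper-catalysed conjugate addition of the Grignard reagent to the β,β-disubstituted enone, in which the bulky C1 substituent sits pseudoaxial (A(1,2) strain with the C10 methyl) and the reagent adds axially to C10 from the opposite face, so the new chain is trans and the methyl cis to the side chain, and the enolate is trapped regiospecifically as the C4=C5 silyl enol ether.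

**Step 6**
Reactants: 10 trimethyl({(3R,4R)-3-methyl-3-(4-methylpent-3-en-1-yl)-4-[(1R)-3-methyl-1-(2,4,6-trimethoxyphenyl)butyl]cyclohex-1-en-1-yl}oxy)silane
Product: 13 (3R,4R)-3-methyl-2-methylidene-3-(4-methylpent-3-en-1-yl)-4-[(1R)-3-methyl-1-(2,4,6-trimethoxyphenyl)butyl]cyclohexan-1-one, via Mannich base 11 (not isolated), via methiodide 12 (not isolated)
Conditions: N,N-dimethylmethyleneiminium iodide (Eschenmoser's salt), CH2Cl2, rt; then MeI; then aq. NaHCO3, CH2Cl2, rt; used at once
Reagents that add atoms: N,N-dimethylmethyleneiminium iodide, C=[N+](C)C.[I-]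
Why: Mannich reaction of the regiodefined silyl enol ether at C5, N-quaternisation and E1cB loss of trimethylamine (α-methylenation); the exocyclic enone cannot migrate into the ring because C10 is quaternary.

**Step 7**
Reactants: 13 (3R,4R)-3-methyl-2-methylidene-3-(4-methylpent-3-en-1-yl)-4-[(1R)-3-methyl-1-(2,4,6-trimethoxyphenyl)butyl]cyclohexan-1-one
Product: 15 (4R,4aR,7S,8aS)-7-(2-hydroxypropan-2-yl)-4a-methyl-4-[(1R)-3-methyl-1-(2,4,6-trimethoxyphenyl)butyl]octahydronaphthalen-1(2H)-one, via tertiary formate 14 (not isolated)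
Conditions: HCO2H–CH2Cl2 (1:1), 0.01 M, 0 °C → rt; then K2CO3, MeOH, rt
Reagents that add atoms: formic acid, OC=O
Why: Formic acid activates the C4 carbonyl of the α-methylene ketone, the unhindered exocyclic C6 becomes electrophilic, and the trisubstituted C7=C11 alkene attacks it through C7 (Markovnikov), forming C6–C7 and a tertiary C11 cation that the solvent traps as the formate, after which the ring A enol tautomerises and K2CO3/MeOH cleaves the formate. The closest known reaction types are the acid-induced cationic enone–olefin (vinylogous Prins) cyclization, i.e. conjugate addition of an alkene to a Lewis or Brønsted acid-activated enone, and the hydrative Prins cyclization of citronellal to p-menthane-3,8-diol. Ring B closes through a six-membered chair transition state, endo with respect to the C5=C6 enone double bond and exo with respect to the C7=C11 alkene. C7 is set by this chair: ring A forces the C10 methyl axial on the forming ring, and the developing C(CH3)2 cation takes the equatorial position, cis to that methyl. C5 is set under thermodynamic control during the K2CO3/MeOH stage, the trans ring fusion being the only arrangement with both the C1 side chain and the C7 group equatorial. The step needs cation capture to outrun proton loss, 1,2-hydride shift and the concerted ene pathway (which would demand an axial prenyl terminus and give the C7 epimer), and intramolecular attack to outrun enone oligomerisation; the ionising, nucleophilic solvent, high dilution and the hindered, non-isomerisable enone next to quaternary C10 are meant to secure this.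

**Step 8**
Reactants: 15 (4R,4aR,7S,8aS)-7-(2-hydroxypropan-2-yl)-4a-methyl-4-[(1R)-3-methyl-1-(2,4,6-trimethoxyphenyl)butyl]octahydronaphthalen-1(2H)-one
Product: 16 (1R,4R,4aR,7S,8aS)-7-(2-hydroxypropan-2-yl)-1,4a-dimethyl-4-[(1R)-3-methyl-1-(2,4,6-trimethoxyphenyl)butyl]decahydronaphthalen-1-ol
Conditions: MeLi (4 equiv), Et2O–THF, −78 → 0 °C; H2O
Reagents that add atoms: methyllithium, [Li]C
Why: 1,2-Addition of MeLi (the first equivalent deprotonates the C11 alcohol) to the C4 ketone from the equatorial direction, because the axial trajectory is blocked by the syn-axial C10 methyl, giving the axial hydroxyl cis to the angular methyl and the equatorial C4 methyl.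

**Step 9**
Reactants: 16 (1R,4R,4aR,7S,8aS)-7-(2-hydroxypropan-2-yl)-1,4a-dimethyl-4-[(1R)-3-methyl-1-(2,4,6-trimethoxyphenyl)butyl]decahydronaphthalen-1-ol
Product: 17 (1R,4R,4aR,7S,8aS)-4-[(1R)-1-(3,5-dibromo-2,4,6-trimethoxyphenyl)-3-methylbutyl]-7-(2-hydroxypropan-2-yl)-1,4a-dimethyldecahydronaphthalen-1-ol
Conditions: NBS (2.1 equiv), MeCN, 0 °C
Reagents that add atoms: N-bromosuccinimide, O=C1CCC(=O)N1Br
Why: Electrophilic aromatic bromination of the two remaining ring positions, each flanked by two methoxy groups, under neutral conditions that leave both tertiary alcohols untouched.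

**Step 10**
Reactants: 17 (1R,4R,4aR,7S,8aS)-4-[(1R)-1-(3,5-dibromo-2,4,6-trimethoxyphenyl)-3-methylbutyl]-7-(2-hydroxypropan-2-yl)-1,4a-dimethyldecahydronaphthalen-1-ol
Product: 19 5-{(1R)-1-[(1R,4R,4aS,6S,8aR)-4-hydroxy-6-(2-hydroxypropan-2-yl)-4,8a-dimethyldecahydronaphthalen-1-yl]-3-methylbutyl}-2,4,6-trimethoxybenzene-1,3-dicarbaldehyde, via dilithio arene 18 (not isolated)
Conditions: t-BuLi (6.5 equiv), THF, −78 °C; then DMF, −78 °C → rt; H2O
Reagents that add atoms: N,N-dimethylformamide, CN(C)C=O
Why: Twofold bromine–lithium exchange (after deprotonation of both alcohols) gives a dilithio arene in which each C–Li is chelated by two ortho methoxy groups, and DMF formylates both positions under basic conditions compatible with the tertiary alkoxides (halogen–lithium exchange and formylation).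

**Step 11**
Reactants: 19 5-{(1R)-1-[(1R,4R,4aS,6S,8aR)-4-hydroxy-6-(2-hydroxypropan-2-yl)-4,8a-dimethyldecahydronaphthalen-1-yl]-3-methylbutyl}-2,4,6-trimethoxybenzene-1,3-dicarbaldehyde
Product: 20 5-{(1R)-1-[(1R,4R,4aS,6S,8aR)-4-hydroxy-6-(2-hydroxypropan-2-yl)-4,8a-dimethyldecahydronaphthalen-1-yl]-3-methylbutyl}-2,4,6-trihydroxybenzene-1,3-dicarbaldehyde
Conditions: NaSEt (excess), DMF, 110 °C; then 1 M HCl
Reagents that add atoms: none
Why: All three methoxy groups are ortho or para to a formyl group, so the phenoxide leaving groups are vinylogous carboxylates and thiolate SN2 demethylation proceeds under basic conditions that spare the two tertiary alcohols, which acidic ether cleavage would dehydrate.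

**Compound list**

1 | 3-methylcyclohex-2-en-1-one | CC1=CC(=O)CCC1 | starting material
2 | tert-butyl(dimethyl)[(3-methylcyclohexa-1,3-dien-1-yl)oxy]silane | CC1=CCCC(O[Si](C)(C)C(C)(C)C)=C1 | intermediate
3 | 2-hydroxy-4,6-dimethoxybenzaldehyde | COc1cc(O)c(C=O)c(OC)c1 | starting material
4 | 2-(1-hydroxy-3-methylbutyl)-3,5-dimethoxyphenol (racemic) | CC(C)CC(O)c1c(O)cc(OC)cc1OC | intermediate
5 | (6Z)-3,5-dimethoxy-6-(3-methylbutylidene)cyclohexa-2,4-dien-1-one (o-quinone methide) | CC(C)C\C=C1/C(=O)C=C(OC)C=C1OC | intermediate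
6 | (4R)-4-[(1R)-1-(2-hydroxy-4,6-dimethoxyphenyl)-3-methylbutyl]-3-methylcyclohex-2-en-1-one | CC(C)C[C@@H](c1c(O)cc(OC)cc1OC)[C@H]1CCC(=O)C=C1C | intermediate
7 | (4R)-3-methyl-4-[(1R)-3-methyl-1-(2,4,6-trimethoxyphenyl)butyl]cyclohex-2-en-1-one | CC(C)C[C@@H](c1c(OC)cc(OC)cc1OC)[C@H]1CCC(=O)C=C1C | intermediate
8 | 5-bromo-2-methylpent-2-ene | CC(C)=CCCBr | starting material
9 | (4-methylpent-3-en-1-yl)magnesium bromide | CC(C)=CCC[Mg]Br | intermediate
10 | trimethyl({(3R,4R)-3-methyl-3-(4-methylpent-3-en-1-yl)-4-[(1R)-3-methyl-1-(2,4,6-trimethoxyphenyl)butyl]cyclohex-1-en-1-yl}oxy)silane | CC(C)C[C@@H](c1c(OC)cc(OC)cc1OC)[C@H]1CCC(O[Si](C)(C)C)=C[C@]1(C)CCC=C(C)C | intermediate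
11 | (3R,4R)-2-[(dimethylamino)methyl]-3-methyl-3-(4-methylpent-3-en-1-yl)-4-[(1R)-3-methyl-1-(2,4,6-trimethoxyphenyl)butyl]cyclohexan-1-one (C2 epimers) | CC(C)C[C@@H](c1c(OC)cc(OC)cc1OC)[C@H]1CCC(=O)C(CN(C)C)[C@]1(C)CCC=C(C)C | intermediate
12 | N,N,N-trimethyl-1-{(1R,6R)-1-methyl-1-(4-methylpent-3-en-1-yl)-6-[(1R)-3-methyl-1-(2,4,6-trimethoxyphenyl)butyl]-3-oxocyclohexan-2-yl}methanaminium iodide (C2 epimers) | CC(C)C[C@@H](c1c(OC)cc(OC)cc1OC)[C@H]1CCC(=O)C(C[N+](C)(C)C)[C@]1(C)CCC=C(C)C.[I-] | intermediate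
13 | (3R,4R)-3-methyl-2-methylidene-3-(4-methylpent-3-en-1-yl)-4-[(1R)-3-methyl-1-(2,4,6-trimethoxyphenyl)butyl]cyclohexan-1-one | CC(C)C[C@@H](c1c(OC)cc(OC)cc1OC)[C@H]1CCC(=O)C(=C)[C@]1(C)CCC=C(C)C | intermediate
14 | 2-{(2S,4aR,5R,8aS)-4a-methyl-5-[(1R)-3-methyl-1-(2,4,6-trimethoxyphenyl)butyl]-8-oxodecahydronaphthalen-2-yl}propan-2-yl formate | CC(C)C[C@@H](c1c(OC)cc(OC)cc1OC)[C@H]1CCC(=O)[C@H]2C[C@@H](C(C)(C)OC=O)CC[C@]12C | intermediate
15 | (4R,4aR,7S,8aS)-7-(2-hydroxypropan-2-yl)-4a-methyl-4-[(1R)-3-methyl-1-(2,4,6-trimethoxyphenyl)butyl]octahydronaphthalen-1(2H)-one | CC(C)C[C@@H](c1c(OC)cc(OC)cc1OC)[C@H]1CCC(=O)[C@H]2C[C@@H](C(C)(C)O)CC[C@]12C | intermediate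
16 | (1R,4R,4aR,7S,8aS)-7-(2-hydroxypropan-2-yl)-1,4a-dimethyl-4-[(1R)-3-methyl-1-(2,4,6-trimethoxyphenyl)butyl]decahydronaphthalen-1-ol | CC(C)C[C@@H](c1c(OC)cc(OC)cc1OC)[C@H]1CC[C@@](C)(O)[C@H]2C[C@@H](C(C)(C)O)CC[C@]12C | intermediate
17 | (1R,4R,4aR,7S,8aS)-4-[(1R)-1-(3,5-dibromo-2,4,6-trimethoxyphenyl)-3-methylbutyl]-7-(2-hydroxypropan-2-yl)-1,4a-dimethyldecahydronaphthalen-1-ol | CC(C)C[C@@H](c1c(OC)c(Br)c(OC)c(Br)c1OC)[C@H]1CC[C@@](C)(O)[C@H]2C[C@@H](C(C)(C)O)CC[C@]12C | intermediate
18 | 3,5-dilithio-2,4,6-trimethoxyphenyl dilithium dialkoxide derived from 17 (dilithio arene) | CC(C)C[C@@H](c1c(OC)c([Li])c(OC)c([Li])c1OC)[C@H]1CC[C@@](C)(O[Li])[C@H]2C[C@@H](C(C)(C)O[Li])CC[C@]12C | intermediate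
19 | 5-{(1R)-1-[(1R,4R,4aS,6S,8aR)-4-hydroxy-6-(2-hydroxypropan-2-yl)-4,8a-dimethyldecahydronaphthalen-1-yl]-3-methylbutyl}-2,4,6-trimethoxybenzene-1,3-dicarbaldehyde | CC(C)C[C@@H](c1c(OC)c(C=O)c(OC)c(C=O)c1OC)[C@H]1CC[C@@](C)(O)[C@H]2C[C@@H](C(C)(C)O)CC[C@]12C | intermediate
20 | 5-{(1R)-1-[(1R,4R,4aS,6S,8aR)-4-hydroxy-6-(2-hydroxypropan-2-yl)-4,8a-dimethyldecahydronaphthalen-1-yl]-3-methylbutyl}-2,4,6-trihydroxybenzene-1,3-dicarbaldehyde | CC(C)C[C@@H](c1c(O)c(C=O)c(O)c(C=O)c1O)[C@H]1CC[C@@](C)(O)[C@H]2C[C@@H](C(C)(C)O)CC[C@]12C | target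

**Step count and risks**

Total step count: 11. Longest linear sequence: 10 steps (steps 1, 3–11 from 3-methylcyclohex-2-en-1-one; equally steps 2–11 from 2-hydroxy-4,6-dimethoxybenzaldehyde).

Steps most likely to fail:

1. Step 3 (proposed new method). What may go wrong: poor facial selectivity at C1' and C1 if the addition runs through a loosely bound, stepwise cation outside the catalyst pocket, and competing hydrolysis of the dienol ether. Fallback (known chemistry), setting out from 2 and 4: the same γ-coupling is run with an achiral acid (diphenyl hydrogen phosphate or BF3·OEt2), the established acid-mediated vinylogous Mukaiyama–Michael reaction of silyl dienol ethers with benzylic cation or o-quinone methide electrophiles. The racemic product is then resolved by preparative chromatography on a chiral stationary phase. The unwanted enantiomer (4S)-4-[(1S)-1-(2-hydroxy-4,6-dimethoxyphenyl)-3-methylbutyl]-3-methylcyclohex-2-en-1-one F1 is discarded, and the wanted enantiomer is 6, where the route is rejoined. The C4-epimeric diastereomers can be equilibrated through the γ-position with DBU and recycled.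

2. Step 7 (key step). What may go wrong: capture of the C11 cation by formate loses to proton loss (isopropenyl and isopropylidene mixtures) or to a 1,2-hydride shift from C7, or the exocyclic enone oligomerises before it cyclises. Fallback, setting out from 7: the conjugate addition of step 5 is run with the Grignard reagent of (E)-(5-bromo-2-methylpent-2-en-1-yl)trimethylsilane F2, giving the silyl enol ether trimethyl({(3R,4R)-3-methyl-3-[(3E)-4-methyl-5-(trimethylsilyl)pent-3-en-1-yl]-4-[(1R)-3-methyl-1-(2,4,6-trimethoxyphenyl)butyl]cyclohex-1-en-1-yl}oxy)silane F3. This is methylenated as in step 6 to (3R,4R)-3-methyl-2-methylidene-3-[(3E)-4-methyl-5-(trimethylsilyl)pent-3-en-1-yl]-4-[(1R)-3-methyl-1-(2,4,6-trimethoxyphenyl)butyl]cyclohexan-1-one F4. TiCl4 (CH2Cl2, −78 °C) then triggers an intramolecular Hosomi–Sakurai conjugate allylation through the same chair, in which the β-silyl cation collapses only to the isopropenyl group, giving (4R,4aR,7S,8aS)-4a-methyl-4-[(1R)-3-methyl-1-(2,4,6-trimethoxyphenyl)butyl]-7-(prop-1-en-2-yl)octahydronaphthalen-1(2H)-one F5. Mukaiyama hydration (Co(acac)2, PhSiH3, O2, i-PrOH) converts F5 into 15, where the route is rejoined.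

3. Step 10. What may go wrong: incomplete second bromine–lithium exchange or protonation of the polylithiated intermediate, leading to mono-formylated and debrominated material. Fallback, setting out from 16 (steps 9 and 10 are bypassed): after deprotonation of both alcohols, directed ortho-lithiation (n-BuLi, TMEDA, THF, 0 °C) and DMF give the mono-aldehyde 3-{(1R)-1-[(1R,4R,4aS,6S,8aR)-4-hydroxy-6-(2-hydroxypropan-2-yl)-4,8a-dimethyldecahydronaphthalen-1-yl]-3-methylbutyl}-2,4,6-trimethoxybenzaldehyde F6. Its formyl group is masked in the flask as the α-amino alkoxide with lithium N,N,N'-trimethylethylenediamide, the last ring C–H (between two methoxy groups) is lithiated with n-BuLi and quenched with DMF, and aqueous work-up gives 19, where the route is rejoined.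

**Further compounds**

F1 | step 3 | (4S)-4-[(1S)-1-(2-hydroxy-4,6-dimethoxyphenyl)-3-methylbutyl]-3-methylcyclohex-2-en-1-one | CC(C)C[C@H](c1c(O)cc(OC)cc1OC)[C@@H]1CCC(=O)C=C1C
F2 | step 7 | (E)-(5-bromo-2-methylpent-2-en-1-yl)trimethylsilane | C[Si](C)(C)C/C(C)=C/CCBr
F3 | step 7 | trimethyl({(3R,4R)-3-methyl-3-[(3E)-4-methyl-5-(trimethylsilyl)pent-3-en-1-yl]-4-[(1R)-3-methyl-1-(2,4,6-trimethoxyphenyl)butyl]cyclohex-1-en-1-yl}oxy)silane | CC(C)C[C@@H](c1c(OC)cc(OC)cc1OC)[C@H]1CCC(O[Si](C)(C)C)=C[C@]1(C)CC/C=C(\C)C[Si](C)(C)C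
F4 | step 7 | (3R,4R)-3-methyl-2-methylidene-3-[(3E)-4-methyl-5-(trimethylsilyl)pent-3-en-1-yl]-4-[(1R)-3-methyl-1-(2,4,6-trimethoxyphenyl)butyl]cyclohexan-1-one | CC(C)C[C@@H](c1c(OC)cc(OC)cc1OC)[C@H]1CCC(=O)C(=C)[C@]1(C)CC/C=C(\C)C[Si](C)(C)C
F5 | step 7 | (4R,4aR,7S,8aS)-4a-methyl-4-[(1R)-3-methyl-1-(2,4,6-trimethoxyphenyl)butyl]-7-(prop-1-en-2-yl)octahydronaphthalen-1(2H)-one | CC(C)C[C@@H](c1c(OC)cc(OC)cc1OC)[C@H]1CCC(=O)[C@H]2C[C@@H](C(C)=C)CC[C@]12C
F6 | step 10 | 3-{(1R)-1-[(1R,4R,4aS,6S,8aR)-4-hydroxy-6-(2-hydroxypropan-2-yl)-4,8a-dimethyldecahydronaphthalen-1-yl]-3-methylbutyl}-2,4,6-trimethoxybenzaldehyde | CC(C)C[C@@H](c1c(OC)c(C=O)c(OC)cc1OC)[C@H]1CC[C@@](C)(O)[C@H]2C[C@@H](C(C)(C)O)CC[C@]12C
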